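The teal run, at 115 °C, has product at 41.9% after 120 min, and that stall is where you start.

the same everywhere: partner 0.0312 M

| charge | substrate | protic impurity | temperature | remark | time |
|---|---|---|---|---|---|
| violet | 0.026 M | 0.0087 M | 88 °C | run made earlier |  |
| teal | 0.026 M | 0.019 M | 115 °C | run made earlier |  |
| amber | 0.039 M | 0.013 M | 88 °C | run made earlier |  |
| autumn | 0.026 M | 0.0130 M |  | at 75 °C until 3.0 h, from then on at 125 °C | 15 h |
| dusk | 0.026 M | 0.0130 M | 75 °C |  | 15 h |
| winter | 0.026 M | 0.0130 M | 100 °C |  | 15 h |
| dawn | 0.026 M | 0.0130 M | 125 °C |  | 15 h |

violet run (percent of the substrate charged)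

| time / h | product / % |
|---|---|
| 0.667 | 4.7 |
| 1.50 | 10.8 |
| 3.00 | 19.5 |
| 8.00 | 32.9 |

teal run (percent of the substrate charged)

| time / min | product / % |
|---|---|
| 12.0 | 13.6 |
| 25.0 | 24.8 |
| 50.0 | 34.4 |
| 120 | 41.9 |

amber run (percent of the substrate charged)

| time / h | product / % |
|---|---|
| 0.667 | 4.4 |
| 1.50 | 9.8 |
| 3.00 | 16.4 |
| 8.00 | 24.9 |

(each reading ± 0.3 percentage points)

* the flask that comes out highest in amount of product, in percent of the substrate charged, or "all alike" when all lie within 1.5 percentage points (autumn / dusk / winter / dawn / all alike)
* product at the end, in percent of the substrate charged, autumn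
* product at the end, in percent of the substrate charged, dusk
* product at the end, in percent of the substrate charged, winter
* product at the end, in percent of the substrate charged, dawn



Suppose the protic impurity takes partner one for one and quickly, and reckon with what it leaves free. The free-partner ceiling is the partner charge minus the impurity charge, as a percentage of the substrate charged, and 70.0% for autumn, dusk, winter and dawn, whose charges are the same. For teal it comes to 46.9%.

A second way to teal's end uses its curve and no charges. Take a single exponential through the start and the equally spaced readings at 25.0 min and 50.0 min: the plateau is the square of the first reading over twice the first minus the second, 40.5%. The two ways part by 6.4 percentage points, and the curve is the one that cheats, since teal's last reading already stands above that plateau. The ceiling survives, with the same reading below it.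

Teal has reached 89.3% of its ceiling, whereas violet, at 88 °C, has reached 38.0% of its own after 8.00 h. Temperature and time must therefore sort your four flasks beneath one ceiling. Dawn, the hottest, gets teal's share as your commitment: 62.5%, and you pick dawn as highest.

The forecast also picks dawn, with 61% for autumn, 17% for dusk, 46% for winter and 64% for dawn, a dawn figure above yours, on the ground that “hotter flasks win the race”. The flasks give 53.8% for autumn, 20.7% for dusk, 49.0% for winter and 63.5% for dawn, so dawn comes highest.

    partner + intermediate → product (k = 0.0480 /M/s, Ea = 80.0 kJ/mol)
    partner + protic impurity → quenched reagent (k = 0.0180 /M/s, Ea = 81.0 kJ/mol)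
    substrate ⇌ intermediate + leaving ligand (K = 0.00200 M, k = 1.30 × 10⁻⁴ /s, Ea = 105 kJ/mol, ΔH = 8.00 kJ/mol)
    2 substrate → homo dimer (k = 0.00360 /M/s, Ea = 59.0 kJ/mol)
    (constants at 100 °C)

Dawn ends 6.5 points below its ceiling of 70.0%, with 5.42% of its partner left and 36.2% of its substrate in homo dimer. Now take the neighbour, dawn with 0.078 M of partner. Its free partner, 0.0650 M, is more than the 0.026 M of substrate charged, so the free-partner ceiling no longer binds and the cap on its product is the substrate charge, 100%. Substrate is the first main charge to run out there, the limiting reagent, and the neighbour gives 75.6%. It ends with 0% of its substrate and 58% of its partner left, and 24.4% of its substrate stands as homo dimer.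

The readings come from a simulation from invented constants.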